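The data were generated by integration with made-up constants, and the scatter is random.

The ratio of starting material to free catalyst charged is 1200 in the north-east flask, against 400 in the south-west run, with 300 mM of starting material in both.

| flask | starting material | free catalyst | time |
|---|---|---|---|
| east | 150 mM | 0.750 mM |  |
| south | 90.0 mM | 0.750 mM |  |
| south-east | 150 mM | 2.30 mM |  |
| south-west | 300 mM | 0.750 mM |  |
| north-east | 300 mM | 0.250 mM | 19 min |

| run | time / min | [target] / mM |
|---|---|---|
| east run | 0.76 | 5.7 |
| east run | 1.2 | 7.9 |
| east run | 1.9 | 12.9 |
| east run | 3.0 | 18.7 |
| east run | 4.8 | 29.1 |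
| east run | 7.6 | 41.8 |
| east run | 12 | 57.4 |
| east run | 19 | 66.3 |
| south run | 0.76 | 4.9 |
| south run | 1.2 | 7.2 |
| south run | 1.9 | 11.9 |
| south run | 3.0 | 17.7 |
| south run | 4.8 | 26.2 |
| south run | 7.6 | 36.3 |
| south run | 12 | 44.4 |
| south run | 19 | 46.8 |
| south-east run | 0.76 | 15.7 |
| south-east run | 1.2 | 23.9 |
| south-east run | 1.9 | 36.0 |
| south-east run | 3.0 | 54.4 |
| south-east run | 4.8 | 75.7 |
| south-east run | 7.6 | 90.2 |
| south-east run | 12 | 91.4 |
| south-east run | 19 | 85.8 |
| south-west run | 0.76 | 5.3 |
| south-west run | 1.2 | 8.1 |
| south-west run | 1.9 | 12.8 |
| south-west run | 3.0 | 20.0 |
| south-west run | 4.8 | 31.8 |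
| south-west run | 7.6 | 46.7 |
| south-west run | 12 | 66.6 |
| south-west run | 19 | 88.7 |

(each reading ± 0.4 mM)

- Overall: starting material -> target, with free catalyst as catalyst.
- Constant volume, constant temperature.
- Readings of a species count what is bound in complexes too.
- An order is taken over about fifteen percent of the charge, up and down.

* apparent order in [starting material] of the starting rate, round the charge of the east run (the rate where two percent of its starting material have turned into target) (one fixed amount of target, the same in the runs compared)
* apparent order in [free catalyst] of the starting rate, round the charge of the east run (the rate where two percent of its starting material have turned into target)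
* target in the north-east run at 19 min, as a share of the starting material charged

For the bench: the north-east flask holds 300 mM starting material on 0.250 mM free catalyst. The starting-material charge stays as it is: at 3.0 min the south-west run reads 20.0 mM of target and the east run 18.7 mM, on twice the starting material.

The south-west run, with the same starting-material charge, has 118 turnovers by 19 min. This turnover count (turnover number), target formed per free catalyst charged, is carried across on an assumption of my own: an equal count at equal starting-material charge and equal time. In fractions of the charge, my reckoning runs:

south-west: fraction turned 29.6 % × charge ratio 400 = 118 turnovers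

north-east: 118 ÷ charge ratio 1200 = 9.86 % turned

The readings strain that assumption: on one starting-material charge, the south-east run, at 2.30 mM free catalyst, counts 37.3 at 19 min, and the east run, at 0.750 mM, counts 88.4. So my figure for the north-east flask, at the lower free catalyst, is meant as a low estimate.

The forecast gives orders of 0.12 and 0.97 and a north-east share of 12.8 %, higher than my 9.86 %: “Activity falls to about 0.75 by 19 min, giving about 38 mM, or 13%.”

The flask gives orders of 0.090 and 1.0 and a north-east share of 11.0 %.

    free catalyst + starting material ⇌ catalyst-substrate complex, settled at all times (78.60 M⁻¹)
    catalyst-substrate complex ⇌ target + free catalyst (10.02 min⁻¹, 232.2 M⁻¹ min⁻¹)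
    free catalyst + starting material → spent catalyst + starting material (2.454 M⁻¹ min⁻¹)
    starting material → decomposed substrate (0.04752 min⁻¹)

The path from starting material to decomposed substrate makes no difference to that share. The share counts 132 turnovers in the north-east run at 19 min on 0.250 mM free catalyst, more than the 118 of the south-west run on 0.750 mM.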